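**Retrosynthetic overview**
1. The target is (3R)-licoisoflavanone. Its three phenols are traced back to MOM ethers, and its C3 configuration to a racemic, base-labile isoflavanone that is resolved dynamically (asymmetric transfer hydrogenation to the cis-(3R,4R) alcohol, then re-oxidation of C4).
2. Key disconnection: ring C is opened at C4–C4a and at O1–C2. This gives 3,5-bis(methoxymethoxy)phenol (ring A with O1) and an α-aryl acryloyl chloride (C2–C3–C4 with ring B). Forward, a magnesium-templated ortho C-acylation and a 6-endo oxa-Michael closure run in one flask.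
3. Enabling feature: ring A is a phloroglucinol ring. C4a lies ortho to the oxygen-bearing C8a and C5 and para to C7–O, so it is the most nucleophilic arene carbon, and both ortho carbons of the symmetric phenol are equivalent. C2=C3–C4 is an acrylic unit whose CH2 terminus accepts O1, and the acidic C3–H (α to C4=O, benzylic) allows the later dynamic kinetic resolution.
4. The acryloyl unit comes from the acetyl group of 6-acetyl-5-hydroxy-2,2-dimethylchromene (enol triflate, then carbonylation), which is made from 2',4'-dihydroxyacetophenone and prenal.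
5. Ring order: the pyran ring on ring B first (step 1), ring C in the key step; both benzene rings are bought.

Key step: step 7

Remark: the SMILES is read as the (3R) enantiomer (C4 > C2 > C1' > H at C3); 3,5-bis(methoxymethoxy)phenol is treated as not purchasable and is made in step 6.

**Route**

Step 1
Reactants: 1 2',4'-dihydroxyacetophenone; 2 3-methylbut-2-enal (prenal)
Product: 3 1-(5-hydroxy-2,2-dimethyl-2H-chromen-6-yl)ethan-1-one
Conditions: pyridine, 140 °C (sealed tube)
Reagents that add atoms: none
Why: Amine-mediated chromenylation (Knoevenagel-type C-alkylation of the ring carbon between the two oxygens, loss of water to an ortho-quinone methide, 6π oxa-electrocyclization) should give the angular chromene, because the 2'-OH is tied up in a hydrogen bond to the acetyl group and only the 4'-OH closes the pyran ring.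

Step 2
Reactants: 3 1-(5-hydroxy-2,2-dimethyl-2H-chromen-6-yl)ethan-1-one
Product: 4 1-[5-(methoxymethoxy)-2,2-dimethyl-2H-chromen-6-yl]ethan-1-one
Conditions: NaH, MOMCl, DMF, 0 °C to rt
Reagents that add atoms: chloromethyl methyl ether (MOMCl), COCCl
Why: Williamson etherification of the sodium phenolate masks the phenol, which would otherwise be sulfonylated in step 3 and acylated in step 5, as an acetal that survives base, palladium, Grignard and hydride-transfer conditions.

Step 3
Reactants: 4 1-[5-(methoxymethoxy)-2,2-dimethyl-2H-chromen-6-yl]ethan-1-one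
Product: 5 1-[5-(methoxymethoxy)-2,2-dimethyl-2H-chromen-6-yl]ethenyl trifluoromethanesulfonate
Conditions: KN(SiMe3)2, THF, −78 °C; PhNTf2, −78 to 0 °C
Reagents that add atoms: N-phenylbis(trifluoromethanesulfonimide) (PhNTf2), O=S(=O)(N(c1ccccc1)S(=O)(=O)C(F)(F)F)C(F)(F)F
Why: Enol triflate formation: the methyl group is the only enolizable position, so a single potassium enolate forms and is O-sulfonylated to the 1-arylvinyl triflate.

Step 4
Reactants: 5 1-[5-(methoxymethoxy)-2,2-dimethyl-2H-chromen-6-yl]ethenyl trifluoromethanesulfonate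
Product: 6 2-[5-(methoxymethoxy)-2,2-dimethyl-2H-chromen-6-yl]prop-2-enoic acid
Conditions: Pd(OAc)2 (5 mol%), dppp (5 mol%), CO (1 atm), KOAc, DMSO, 60 °C; aq. citric acid work-up
Reagents that add atoms: carbon monoxide, [C-]#[O+]; potassium acetate, CC(=O)[O-].[K+]
Why: Palladium-catalysed hydroxycarbonylation of a vinyl triflate (oxidative addition to zerovalent palladium, CO insertion, capture of the acylpalladium by acetate and acyl exchange of the mixed anhydride) should give the 2-arylacrylic acid without touching the chromene alkene or the MOM ether.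

Step 5
Reactants: 6 2-[5-(methoxymethoxy)-2,2-dimethyl-2H-chromen-6-yl]prop-2-enoic acid
Product: 7 2-[5-(methoxymethoxy)-2,2-dimethyl-2H-chromen-6-yl]prop-2-enoyl chloride
Conditions: 1-chloro-N,N,2-trimethylprop-1-en-1-amine (1.1 equiv), CH2Cl2, 0 °C; volatiles removed, crude 7 used at once
Reagents that add atoms: 1-chloro-N,N,2-trimethylprop-1-en-1-amine, CC(C)=C(Cl)N(C)C
Why: Acid chloride formation with an α-chloroenamine runs under neutral conditions and releases only an amide, so no HCl is formed that could add to the chromene or cleave the MOM ether.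

Step 6
Reactants: 8 phloroglucinol
Product: 9 3,5-bis(methoxymethoxy)phenol
Conditions: NaH (2 equiv), MOMCl (2 equiv), DMF, 0 °C to rt; chromatography
Reagents that add atoms: chloromethyl methyl ether (MOMCl), COCCl
Why: Statistical Williamson etherification of a threefold-symmetric triol needs control only of the degree of alkylation, and the bis-ether should be separable by chromatography from the mono- and tris-ethers.

Step 7
Reactants: 9 3,5-bis(methoxymethoxy)phenol; 7 2-[5-(methoxymethoxy)-2,2-dimethyl-2H-chromen-6-yl]prop-2-enoyl chloride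
Product: 12 rac-5,7-bis(methoxymethoxy)-3-[5-(methoxymethoxy)-2,2-dimethyl-2H-chromen-6-yl]chroman-4-one, via bromomagnesium phenolate 10 (not isolated), via hydroxyaryl vinyl ketone 11 (not isolated)
Conditions: 9, EtMgBr (1.0 equiv), Et2O, 0 °C, then toluene in place of Et2O; 7 in toluene, 0 °C to rt; Et3N (20 mol%), rt; aq. NH4Cl
Reagents that add atoms: none
Why: EtMgBr turns 9 into the bromomagnesium phenolate 10, whose magnesium binds the carbonyl oxygen of 7 and delivers the acyl carbon to an ortho ring carbon through a six-membered cyclic transition state; rearomatization gives the magnesium-chelated 2-acylphenol 11 (C4–C4a bond), its phenolic oxygen adds to the CH2 terminus of the α-aryl enone (O1–C2 bond) and the enol so formed tautomerizes to the ketone. The closest known reaction types are the ortho-selective Friedel–Crafts acylation of bromomagnesium phenolates with α,β-unsaturated acyl chlorides and the oxa-Michael closure of 2'-hydroxyaryl α-aryl vinyl ketones that ends the classical isoflavanone synthesis from deoxybenzoins and formaldehyde. Ring C, the only ring formed, closes in the 6-endo-trig mode, which is easy here because the acceptor carbon is an unsubstituted CH2 and the chelated aryl ketone holds the phenolic oxygen beside it. C3 becomes stereogenic when the enol is protonated on carbon; nothing controls this event, so 12 is expected as the racemate, which is intended because the base-labile C3–H is what step 8 uses to set the configuration. The step needs C- over O-acylation, ortho over para attack and attack at the acyl carbon rather than conjugate alkylation at CH2; the magnesium template in a non-coordinating solvent, the equivalence of the two ortho carbons of 9 and the far higher electrophilicity of the acid chloride carbonyl should secure these. Neutral, aprotic conditions are chosen because the electron-rich chromene alkene and the MOM acetals would not tolerate the protic or strong Lewis acids of a classical Friedel–Crafts acylation.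

Step 8
Reactants: 12 rac-5,7-bis(methoxymethoxy)-3-[5-(methoxymethoxy)-2,2-dimethyl-2H-chromen-6-yl]chroman-4-one
Product: 13 (3R,4R)-5,7-bis(methoxymethoxy)-3-[5-(methoxymethoxy)-2,2-dimethyl-2H-chromen-6-yl]chroman-4-ol
Conditions: RuCl[(R,R)-TsDPEN](p-cymene) (2 mol%), HCO2H/Et3N (2:3), EtOAc, 40 °C
Reagents that add atoms: none
Why: Noyori asymmetric transfer hydrogenation run as a dynamic kinetic resolution: Et3N should racemize 12 through its enol faster than it is reduced, and the (R,R) catalyst should transfer hydride to the carbonyl face that gives the 4R carbinol and anti to the 3-aryl group, so that only the (3R) ketone is consumed and C3 (R) and C4 (R) are set together as the cis alcohol.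

Step 9
Reactants: 13 (3R,4R)-5,7-bis(methoxymethoxy)-3-[5-(methoxymethoxy)-2,2-dimethyl-2H-chromen-6-yl]chroman-4-ol
Product: 14 (3R)-5,7-bis(methoxymethoxy)-3-[5-(methoxymethoxy)-2,2-dimethyl-2H-chromen-6-yl]chroman-4-one
Conditions: Dess–Martin periodinane, CH2Cl2, 0 °C to rt
Reagents that add atoms: none
Why: Dess–Martin oxidation of the benzylic alcohol under non-basic conditions should return the C4 ketone without enolization, so the C3 (R) centre set in step 8 is kept.

Step 10
Reactants: 14 (3R)-5,7-bis(methoxymethoxy)-3-[5-(methoxymethoxy)-2,2-dimethyl-2H-chromen-6-yl]chroman-4-one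
Product: 15 (3R)-5,7-dihydroxy-3-(5-hydroxy-2,2-dimethyl-2H-chromen-6-yl)chroman-4-one
Conditions: ZnBr2, n-PrSH, CH2Cl2, 0 °C, 10 min
Reagents that add atoms: none
Why: Lewis acid-assisted acetal cleavage with a thiol as scavenger for the methoxymethyl cation should remove aryl MOM ethers within minutes at 0 °C, conditions under which neither acid-catalysed enolization at C3 nor addition to the chromene alkene should compete.

**Compound list**
1 | 2',4'-dihydroxyacetophenone | CC(=O)c1ccc(O)cc1O | starting material
2 | 3-methylbut-2-enal (prenal) | CC(C)=CC=O | starting material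
3 | 1-(5-hydroxy-2,2-dimethyl-2H-chromen-6-yl)ethan-1-one | CC(=O)c1ccc2OC(C)(C)C=Cc2c1O | intermediate
4 | 1-[5-(methoxymethoxy)-2,2-dimethyl-2H-chromen-6-yl]ethan-1-one | CC(=O)c1ccc2OC(C)(C)C=Cc2c1OCOC | intermediate
5 | 1-[5-(methoxymethoxy)-2,2-dimethyl-2H-chromen-6-yl]ethenyl trifluoromethanesulfonate | C=C(OS(=O)(=O)C(F)(F)F)c1ccc2OC(C)(C)C=Cc2c1OCOC | intermediate
6 | 2-[5-(methoxymethoxy)-2,2-dimethyl-2H-chromen-6-yl]prop-2-enoic acid | C=C(C(=O)O)c1ccc2OC(C)(C)C=Cc2c1OCOC | intermediate
7 | 2-[5-(methoxymethoxy)-2,2-dimethyl-2H-chromen-6-yl]prop-2-enoyl chloride | C=C(C(=O)Cl)c1ccc2OC(C)(C)C=Cc2c1OCOC | intermediate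
8 | phloroglucinol (benzene-1,3,5-triol) | Oc1cc(O)cc(O)c1 | starting material
9 | 3,5-bis(methoxymethoxy)phenol | COCOc1cc(O)cc(OCOC)c1 | intermediate
10 | bromomagnesium 3,5-bis(methoxymethoxy)phenolate | COCOc1cc(O[Mg]Br)cc(OCOC)c1 | intermediate
11 | 1-[2-hydroxy-4,6-bis(methoxymethoxy)phenyl]-2-[5-(methoxymethoxy)-2,2-dimethyl-2H-chromen-6-yl]prop-2-en-1-one | C=C(C(=O)c1c(O)cc(OCOC)cc1OCOC)c1ccc2OC(C)(C)C=Cc2c1OCOC | intermediate
12 | rac-5,7-bis(methoxymethoxy)-3-[5-(methoxymethoxy)-2,2-dimethyl-2H-chromen-6-yl]chroman-4-one | CC1(C)C=Cc2c(ccc(C3COc4cc(OCOC)cc(OCOC)c4C3=O)c2OCOC)O1 | intermediate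
13 | (3R,4R)-5,7-bis(methoxymethoxy)-3-[5-(methoxymethoxy)-2,2-dimethyl-2H-chromen-6-yl]chroman-4-ol | CC1(C)C=Cc2c(ccc([C@@H]3COc4cc(OCOC)cc(OCOC)c4[C@@H]3O)c2OCOC)O1 | intermediate
14 | (3R)-5,7-bis(methoxymethoxy)-3-[5-(methoxymethoxy)-2,2-dimethyl-2H-chromen-6-yl]chroman-4-one | CC1(C)C=Cc2c(ccc([C@@H]3COc4cc(OCOC)cc(OCOC)c4C3=O)c2OCOC)O1 | intermediate
15 | (3R)-5,7-dihydroxy-3-(5-hydroxy-2,2-dimethyl-2H-chromen-6-yl)chroman-4-one | CC1(C)C=Cc2c(ccc([C@@H]3COc4cc(O)cc(O)c4C3=O)c2O)O1 | target

Total step count: 10
Longest linear sequence: 9 steps (steps 1–5 and 7–10, from 2',4'-dihydroxyacetophenone)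

**Steps most likely to fail**

Step 7. The phenolate may be acylated on oxygen instead of carbon, the acryloyl chloride may oligomerize before C-acylation, or the neighbouring MOM oxygen may attack the acyl chloride with loss of the acetal. The fallback forms the two bonds in separate, known operations; it sets out from 6 and 8 and comes back at 12.
- Amide coupling of 6 (EDC·HCl, MeNHOMe·HCl, i-Pr2NEt, CH2Cl2) gives the Weinreb amide N-methoxy-N-methyl-2-[5-(methoxymethoxy)-2,2-dimethyl-2H-chromen-6-yl]prop-2-enamide F1.
- Exhaustive etherification of 8 (NaH, MOMCl, DMF) gives 1,3,5-tris(methoxymethoxy)benzene F2, which n-BuLi (THF, 0 °C) should lithiate between two MOM-oxy groups to 2-lithio-1,3,5-tris(methoxymethoxy)benzene F3.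
- Addition of F3 to F1 (THF, −78 °C; the chelated adduct stops at the ketone stage) should give after work-up 2-[5-(methoxymethoxy)-2,2-dimethyl-2H-chromen-6-yl]-1-[2,4,6-tris(methoxymethoxy)phenyl]prop-2-en-1-one F4.
- MgBr2·OEt2 (Et2O/CH2Cl2, 0 °C) should remove by chelation one of the two equivalent MOM groups that flank the carbonyl, giving 11, and NaOAc in EtOH closes 11 to 12.

Step 10. Acid-promoted enolization at C3 (erosion of enantiomeric purity) or addition of thiol or acid across the chromene alkene may accompany the acetal cleavage. The fallback changes the protecting group to a fluoride-labile one at the racemic stage; it sets out from 12 and comes back at 15.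
- All MOM groups are removed from 12 where racemization does not matter (HCl in MeOH/THF, 40 °C) to give rac-5,7-dihydroxy-3-(5-hydroxy-2,2-dimethyl-2H-chromen-6-yl)chroman-4-one F6.
- Silylation (TBSOTf, 2,6-lutidine, CH2Cl2) gives rac-5,7-bis(tert-butyldimethylsilyloxy)-3-[5-(tert-butyldimethylsilyloxy)-2,2-dimethyl-2H-chromen-6-yl]chroman-4-one F7.
- The conditions of step 8 should give (3R,4R)-5,7-bis(tert-butyldimethylsilyloxy)-3-[5-(tert-butyldimethylsilyloxy)-2,2-dimethyl-2H-chromen-6-yl]chroman-4-ol F8.
- The conditions of step 9 should give (3R)-5,7-bis(tert-butyldimethylsilyloxy)-3-[5-(tert-butyldimethylsilyloxy)-2,2-dimethyl-2H-chromen-6-yl]chroman-4-one F9.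
- Et3N·3HF (MeCN, 0 °C), a non-basic fluoride source, then frees the three phenols of F9 and gives 15.

Step 8. Hydride transfer to the hindered, electron-rich ketone flanked by the 5-alkoxy group may be slow, so that reduction and racemization rates mismatch, conversion stalls or the diastereoselectivity erodes; the electron-rich benzylic alcohol may also ionize. The fallback replaces the reduction–oxidation detour by an enantioselective protonation; it sets out from 12 and comes back at 14.
- LiN(SiMe3)2 and Me3SiCl (THF, −78 °C) convert 12 into the silyl enol ether {[5,7-bis(methoxymethoxy)-3-[5-(methoxymethoxy)-2,2-dimethyl-2H-chromen-6-yl]-2H-chromen-4-yl]oxy}trimethylsilane F5.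
- Catalytic enantioselective protonation of F5 (BINOL-derived chiral N-triflyl thiophosphoramide, 5 mol%, phenol as the stoichiometric achiral proton source, toluene, rt) should give 14 directly.
- The catalyst enantiomer is chosen after the sense of induction has been assigned on a first run; step 9 is then not needed.

Further compounds
F1 | step 7 | N-methoxy-N-methyl-2-[5-(methoxymethoxy)-2,2-dimethyl-2H-chromen-6-yl]prop-2-enamide | C=C(C(=O)N(C)OC)c1ccc2OC(C)(C)C=Cc2c1OCOC
F2 | step 7 | 1,3,5-tris(methoxymethoxy)benzene | COCOc1cc(OCOC)cc(OCOC)c1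
F3 | step 7 | 2-lithio-1,3,5-tris(methoxymethoxy)benzene | [Li]c1c(OCOC)cc(OCOC)cc1OCOC
F4 | step 7 | 2-[5-(methoxymethoxy)-2,2-dimethyl-2H-chromen-6-yl]-1-[2,4,6-tris(methoxymethoxy)phenyl]prop-2-en-1-one | C=C(C(=O)c1c(OCOC)cc(OCOC)cc1OCOC)c1ccc2OC(C)(C)C=Cc2c1OCOC
F5 | step 8 | {[5,7-bis(methoxymethoxy)-3-[5-(methoxymethoxy)-2,2-dimethyl-2H-chromen-6-yl]-2H-chromen-4-yl]oxy}trimethylsilane | CC1(C)C=Cc2c(ccc(C3=C(O[Si](C)(C)C)c4c(OCOC)cc(OCOC)cc4OC3)c2OCOC)O1
F6 | step 10 | rac-5,7-dihydroxy-3-(5-hydroxy-2,2-dimethyl-2H-chromen-6-yl)chroman-4-one | CC1(C)C=Cc2c(ccc(C3COc4cc(O)cc(O)c4C3=O)c2O)O1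
F7 | step 10 | rac-5,7-bis(tert-butyldimethylsilyloxy)-3-[5-(tert-butyldimethylsilyloxy)-2,2-dimethyl-2H-chromen-6-yl]chroman-4-one | CC1(C)C=Cc2c(ccc(C3COc4cc(O[Si](C)(C)C(C)(C)C)cc(O[Si](C)(C)C(C)(C)C)c4C3=O)c2O[Si](C)(C)C(C)(C)C)O1
F8 | step 10 | (3R,4R)-5,7-bis(tert-butyldimethylsilyloxy)-3-[5-(tert-butyldimethylsilyloxy)-2,2-dimethyl-2H-chromen-6-yl]chroman-4-ol | CC1(C)C=Cc2c(ccc([C@@H]3COc4cc(O[Si](C)(C)C(C)(C)C)cc(O[Si](C)(C)C(C)(C)C)c4[C@@H]3O)c2O[Si](C)(C)C(C)(C)C)O1
F9 | step 10 | (3R)-5,7-bis(tert-butyldimethylsilyloxy)-3-[5-(tert-butyldimethylsilyloxy)-2,2-dimethyl-2H-chromen-6-yl]chroman-4-one | CC1(C)C=Cc2c(ccc([C@@H]3COc4cc(O[Si](C)(C)C(C)(C)C)cc(O[Si](C)(C)C(C)(C)C)c4C3=O)c2O[Si](C)(C)C(C)(C)C)O1
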